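**Retrosynthetic overview**

1. Sarothralin 23 is cut at the methylene bridge: isobutyrylfilicinic acid 21 (two steps from phloroglucinol 18) adds through carbon to the ortho-quinone methide released from benzylic methyl ether 17, so ring A carries the bridge carbon from the start.
2. 17 comes from hydroxybenzophenone 13 by O-prenylation of its single free phenol and removal of two MOM groups without protic acid.
3. 13 is cut across two neighbouring ring A bonds, aryl–C(=O)Ph and aryl–O. In ring A the benzoyl carbon and the prenyloxy carbon are adjacent; the benzoyl carbon's other neighbour is an oxygenated carbon and the prenyloxy carbon's other neighbour is the only ring C–H. This is the pattern left when benzoic acid 11 adds across 3-alkoxybenzyne 12 and its acyl group moves from oxygen to carbon.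
4. Aryne precursor 10 comes from the symmetrical phenol 6 (bromination, retro-Brook shift, triflation), which is made from 2,4,6-trihydroxybenzaldehyde 1; the formyl carbon of 1 becomes the bridge carbon.
5. No ring is built: ring A (from 1) and the filicinic ring (from 18) are preformed six-membered carbocycles, joined in the last step.

Key step: step 8

Remark: the target has no stereocentre and is drawn as one enol tautomer of the acylfilicinic ring, so no stereocontrol is needed. The benzylic oxygen is carried as a methyl ether so that it survives the MOM removal and ionises only in the last step, and the para oxygen is masked as an allyl ether so that no hydrogenolysis is needed near the electron-rich benzylic C–O bond.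

**Route**

Step 1
Reactants: 1 2,4,6-trihydroxybenzaldehyde
Product: 2 4-(allyloxy)-2,6-dihydroxybenzaldehyde
Conditions: allyl bromide (1.0 equiv), K2CO3 (1.0 equiv), acetone, 0 °C to rt
Reagents that add atoms: allyl bromide, C=CCBr
Why: The 4-hydroxyl is para to the formyl group and is the only one not hydrogen-bonded to it, so it is the most acidic and should be alkylated first in a Williamson etherification with one equivalent of halide.

Step 2
Reactants: 2 4-(allyloxy)-2,6-dihydroxybenzaldehyde
Product: 3 4-(allyloxy)-2,6-bis(methoxymethoxy)benzaldehyde
Conditions: NaH (2.4 equiv), MOMCl (2.4 equiv), DMF, 0 °C to rt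
Reagents that add atoms: chloromethyl methyl ether, COCCl
Why: Full deprotonation with NaH breaks the chelation to the aldehyde, and the hard chloromethyl ether should alkylate both phenoxide oxygens (Williamson-type acetal formation).

Step 3
Reactants: 3 4-(allyloxy)-2,6-bis(methoxymethoxy)benzaldehyde
Product: 4 [4-(allyloxy)-2,6-bis(methoxymethoxy)phenyl]methanol
Conditions: NaBH4, MeOH/THF, 0 °C
Reagents that add atoms: none
Why: Borohydride reduction of the non-enolisable aryl aldehyde should give the benzylic alcohol and leave the acetals and the allyl ether untouched.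

Step 4
Reactants: 4 [4-(allyloxy)-2,6-bis(methoxymethoxy)phenyl]methanol
Product: 5 5-(allyloxy)-1,3-bis(methoxymethoxy)-2-(methoxymethyl)benzene
Conditions: NaH, MeI, THF, 0 °C to rt
Reagents that add atoms: iodomethane, CI
Why: Williamson methylation of the primary alkoxide gives a benzylic ether that tolerates base, organolithium and fluoride, and is still ionisable in the final step.

Step 5
Reactants: 5 5-(allyloxy)-1,3-bis(methoxymethoxy)-2-(methoxymethyl)benzene
Product: 6 3,5-bis(methoxymethoxy)-4-(methoxymethyl)phenol
Conditions: Pd(PPh3)4 (3 mol %), morpholine (3 equiv), THF, rt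
Reagents that add atoms: none
Why: Tsuji–Trost deallylation: the palladium complex ionises the allyl aryl ether to a π-allyl species that morpholine intercepts, and the acetals and the benzylic ether are not affected.

Step 6
Reactants: 6 3,5-bis(methoxymethoxy)-4-(methoxymethyl)phenol
Product: 7 2-bromo-3,5-bis(methoxymethoxy)-4-(methoxymethyl)phenol
Conditions: NBS (1.0 equiv), CH2Cl2, −78 to −20 °C
Reagents that add atoms: N-bromosuccinimide, O=C1CCC(=O)N1Br
Why: Electrophilic aromatic bromination at one of the two equivalent positions ortho to the free phenol; these are activated by all three oxygens, and one equivalent at low temperature should stop at the monobromide.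

Step 7
Reactants: 7 2-bromo-3,5-bis(methoxymethoxy)-4-(methoxymethyl)phenol
Product: 10 3,5-bis(methoxymethoxy)-4-(methoxymethyl)-2-(trimethylsilyl)phenyl trifluoromethanesulfonate, via aryl trimethylsilyl ether 8 (not isolated), via lithium 2-silylphenoxide 9 (not isolated)
Conditions: HMDS, THF, 65 °C, then evaporate; n-BuLi (1.1 equiv), THF, −78 °C; Tf2O (1.2 equiv), −78 °C to rt
Reagents that add atoms: hexamethyldisilazane, C[Si](C)(C)N[Si](C)(C)C; trifluoromethanesulfonic anhydride, O=S(=O)(OS(=O)(=O)C(F)(F)F)C(F)(F)F; n-butyllithium, [Li]CCCC (lithium of intermediate 9 only)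
Why: O-silylation, bromine–lithium exchange and a retro-Brook 1,3-shift of silicon from oxygen to carbon give the ortho-silyl phenoxide, which is trapped as its triflate in the same flask.

Step 8
Reactants: 10 3,5-bis(methoxymethoxy)-4-(methoxymethyl)-2-(trimethylsilyl)phenyl trifluoromethanesulfonate; 11 benzoic acid
Product: 13 2-hydroxy-4,6-bis(methoxymethoxy)-5-(methoxymethyl)benzophenone, via 3-alkoxybenzyne 12 (not isolated)
Conditions: 11 (1.0 equiv), CsF (4 equiv), THF, 125 °C, sealed tube
Reagents that add atoms: none
Why: Fluoride attacks silicon and triflate leaves to give aryne 12; benzoate then adds through oxygen to the aryne carbon remote from the neighbouring methoxymethoxy group, so that the aryl anion develops on the carbon beside that inductively withdrawing oxygen, which is also the outcome predicted by the distortion of a 3-alkoxyaryne. The anion attacks the ester carbonyl through a four-membered transition state and the benzoyl group moves from oxygen to carbon, ending as the caesium phenoxide of the ortho-hydroxybenzophenone. The closest known reaction type is the insertion of arynes into the C–O bond of carboxylic acids (σ-insertion with acyl transfer), which gives ortho-hydroxyaryl ketones. No ring is closed and no stereocentre is formed. The step needs regioselective oxygen attack, secured by the 3-alkoxy group against a flank that is only C–H, and acyl transfer faster than protonation of the aryl anion, favoured by the high temperature, the aprotic medium and no more than one equivalent of acid. The symmetry of phenol 6 fixes the positions of silicon and triflate in 10 without ambiguity, and the phenol set free is the only unprotected oxygen and is the one that must carry the prenyl group.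

Step 9
Reactants: 13 2-hydroxy-4,6-bis(methoxymethoxy)-5-(methoxymethyl)benzophenone; 14 prenyl bromide
Product: 15 4,6-bis(methoxymethoxy)-5-(methoxymethyl)-2-(3-methylbut-2-enyloxy)benzophenone
Conditions: 14 (1.3 equiv), K2CO3, DMF, rt
Reagents that add atoms: none
Why: Williamson O-alkylation (SN2 at the primary allylic bromide) of the only free phenol; the polar aprotic solvent favours O- over C-alkylation.

Step 10
Reactants: 15 4,6-bis(methoxymethoxy)-5-(methoxymethyl)-2-(3-methylbut-2-enyloxy)benzophenone
Product: 17 4,6-dihydroxy-5-(methoxymethyl)-2-(3-methylbut-2-enyloxy)benzophenone, via bis(trimethylsilyl) ether 16 (not isolated)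
Conditions: TMSOTf (4 equiv), 2,2'-bipyridyl (6 equiv), MeCN, 0 °C to rt; then H2O
Reagents that add atoms: trimethylsilyl trifluoromethanesulfonate, C[Si](C)(C)OS(=O)(=O)C(F)(F)F (silyl groups of intermediate 16 only)
Why: The silyl triflate–bipyridyl pair converts aryl MOM ethers into aryl silyl ethers that water then hydrolyses, a chemoselective acetal cleavage without protic acid, chosen so that the acid-labile prenyl ether and the benzylic methyl ether should survive.

Step 11
Reactants: 18 phloroglucinol; 19 isobutyryl chloride
Product: 20 2-methyl-1-(2,4,6-trihydroxyphenyl)propan-1-one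
Conditions: AlCl3 (3 equiv), PhNO2, rt to 60 °C; aq. HCl
Reagents that add atoms: none
Why: Friedel–Crafts acylation of the electron-rich ring; the first acyl group deactivates the ring, so monoacylation is expected.

Step 12
Reactants: 20 2-methyl-1-(2,4,6-trihydroxyphenyl)propan-1-one
Product: 21 isobutyrylfilicinic acid (3,5-dihydroxy-6,6-dimethyl-2-(2-methylpropanoyl)cyclohexa-2,4-dien-1-one)
Conditions: NaOMe (3 equiv), MeI (2.5 equiv), MeOH, 0 °C to rt
Reagents that add atoms: iodomethane, CI
Why: Base-mediated double C-methylation of the acylphloroglucinol at one ring carbon dearomatises the ring to the gem-dimethyl filicinic core (alkylative dearomatisation), the second methyl entering at the already methylated, most nucleophilic carbon.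

Step 13
Reactants: 17 4,6-dihydroxy-5-(methoxymethyl)-2-(3-methylbut-2-enyloxy)benzophenone; 21 isobutyrylfilicinic acid
Product: 23 sarothralin, via ortho-quinone methide 22 (not isolated)
Conditions: 21 (2 equiv), PPTS (10 mol %), 4 Å MS, toluene, 70 °C
Reagents that add atoms: none
Why: Mild acid promotes loss of methanol from the ortho-hydroxybenzyl methyl ether on the trioxygenated ring to give an ortho-quinone methide, and Michael addition of the single C–H carbon of the acylfilicinic acid rearomatises ring A and forms the methylene bridge; PPTS is weak enough for the prenyl aryl ether to be expected to survive.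

**Compound list**

1 | 2,4,6-trihydroxybenzaldehyde | O=Cc1c(O)cc(O)cc1O | starting material
2 | 4-(allyloxy)-2,6-dihydroxybenzaldehyde | O=Cc1c(O)cc(OCC=C)cc1O | intermediate
3 | 4-(allyloxy)-2,6-bis(methoxymethoxy)benzaldehyde | O=Cc1c(OCOC)cc(OCC=C)cc1OCOC | intermediate
4 | [4-(allyloxy)-2,6-bis(methoxymethoxy)phenyl]methanol | OCc1c(OCOC)cc(OCC=C)cc1OCOC | intermediate
5 | 5-(allyloxy)-1,3-bis(methoxymethoxy)-2-(methoxymethyl)benzene | COCc1c(OCOC)cc(OCC=C)cc1OCOC | intermediate
6 | 3,5-bis(methoxymethoxy)-4-(methoxymethyl)phenol | COCc1c(OCOC)cc(O)cc1OCOC | intermediate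
7 | 2-bromo-3,5-bis(methoxymethoxy)-4-(methoxymethyl)phenol | COCc1c(OCOC)cc(O)c(Br)c1OCOC | intermediate
8 | [2-bromo-3,5-bis(methoxymethoxy)-4-(methoxymethyl)phenoxy]trimethylsilane (formed in the flask) | COCc1c(OCOC)cc(O[Si](C)(C)C)c(Br)c1OCOC | intermediate
9 | lithium 3,5-bis(methoxymethoxy)-4-(methoxymethyl)-2-(trimethylsilyl)phenoxide (formed in the flask) | [Li+].[O-]c1cc(OCOC)c(COC)c(OCOC)c1[Si](C)(C)C | intermediate
10 | 3,5-bis(methoxymethoxy)-4-(methoxymethyl)-2-(trimethylsilyl)phenyl trifluoromethanesulfonate | COCc1c(OCOC)cc(OS(=O)(=O)C(F)(F)F)c([Si](C)(C)C)c1OCOC | intermediate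
11 | benzoic acid | OC(=O)c1ccccc1 | starting material
12 | 3,5-bis(methoxymethoxy)-4-(methoxymethyl)-1,2-didehydrobenzene (aryne, formed in the flask) | COCOC1=CC#CC(OCOC)=C1COC | intermediate
13 | 2-hydroxy-4,6-bis(methoxymethoxy)-5-(methoxymethyl)benzophenone | Oc1cc(OCOC)c(COC)c(OCOC)c1C(=O)c1ccccc1 | intermediate
14 | prenyl bromide (1-bromo-3-methylbut-2-ene) | CC(C)=CCBr | starting material
15 | 4,6-bis(methoxymethoxy)-5-(methoxymethyl)-2-(3-methylbut-2-enyloxy)benzophenone | CC(C)=CCOc1cc(OCOC)c(COC)c(OCOC)c1C(=O)c1ccccc1 | intermediate
16 | 5-(methoxymethyl)-2-(3-methylbut-2-enyloxy)-4,6-bis(trimethylsilyloxy)benzophenone (formed in the flask) | CC(C)=CCOc1cc(O[Si](C)(C)C)c(COC)c(O[Si](C)(C)C)c1C(=O)c1ccccc1 | intermediate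
17 | 4,6-dihydroxy-5-(methoxymethyl)-2-(3-methylbut-2-enyloxy)benzophenone | CC(C)=CCOc1cc(O)c(COC)c(O)c1C(=O)c1ccccc1 | intermediate
18 | phloroglucinol | Oc1cc(O)cc(O)c1 | starting material
19 | isobutyryl chloride | CC(C)C(Cl)=O | starting material
20 | 2-methyl-1-(2,4,6-trihydroxyphenyl)propan-1-one | CC(C)C(=O)c1c(O)cc(O)cc1O | intermediate
21 | isobutyrylfilicinic acid, 3,5-dihydroxy-6,6-dimethyl-2-(2-methylpropanoyl)cyclohexa-2,4-dien-1-one | CC(C)C(=O)C1=C(O)C=C(O)C(C)(C)C1=O | intermediate
22 | 4-benzoyl-5-hydroxy-6-methylidene-3-(3-methylbut-2-enyloxy)cyclohexa-2,4-dien-1-one (ortho-quinone methide, formed in the flask) | CC(C)=CCOC1=CC(=O)C(=C)C(O)=C1C(=O)c1ccccc1 | intermediate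
23 | sarothralin, 4-{[3-benzoyl-2,6-dihydroxy-4-(3-methylbut-2-enyloxy)phenyl]methyl}-3,5-dihydroxy-6,6-dimethyl-2-(2-methylpropanoyl)cyclohexa-2,4-dien-1-one | CC(C)=CCOc1cc(O)c(CC2=C(O)C(C)(C)C(=O)C(C(=O)C(C)C)=C2O)c(O)c1C(=O)c1ccccc1 | target

**Step count and risks**

Total step count: 13. Longest linear sequence: 11 (steps 1 to 10, then step 13); the filicinic acid branch is steps 11 and 12.

Steps most likely to fail:

Step 8. The aryl anion may be protonated before the acyl group moves, which would stop at O-arylation. At 125 °C the para-phenoxide of the product may also expel methoxide from the benzylic position. The fallback makes the same two bonds without an aryne and without heat. It sets out from bromophenol 7, which would be O-benzoylated (benzoyl chloride, Et3N, DMAP, CH2Cl2) to 2-bromo-3,5-bis(methoxymethoxy)-4-(methoxymethyl)phenyl benzoate F1. Bromine–lithium exchange with n-BuLi in THF at −100 °C would then trigger an anionic Fries-type 1,3-shift of the benzoyl group from oxygen to the lithiated carbon, which is the carbon beside the methoxymethoxy group. Aqueous work-up returns to the route at 13.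

Step 10. The Lewis acid may ionise the prenyl ether or the trioxygenated benzylic ether while the acetals are cleaved. The fallback removes the acetals before the prenyl group exists. It sets out from 13, which would be O-allylated (allyl bromide, K2CO3, DMF) to 2-(allyloxy)-4,6-bis(methoxymethoxy)-5-(methoxymethyl)benzophenone F2. Dilute HCl in methanol at rt to 40 °C would remove both MOM groups to give 2-(allyloxy)-4,6-dihydroxy-5-(methoxymethyl)benzophenone F3; the allyl ether is stable to acid and the benzylic methyl ether only exchanges with the solvent. Cross-metathesis of F3 with excess 2-methyl-2-butene and second-generation Grubbs catalyst in CH2Cl2 at 40 °C would turn the allyl ether into the prenyl ether and return to the route at 17.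

Step 13. Methanol loss may be sluggish, the quinone methide may be attacked by the free ring position of a second molecule, or the methylene bridge may exchange between partners to give symmetrical dimers under prolonged acid and heat. The fallback generates the quinone methide under base at room temperature. It sets out from 17, which would be heated with dimethylamine in THF at 50 °C to give the Mannich base 5-[(dimethylamino)methyl]-4,6-dihydroxy-2-(3-methylbut-2-enyloxy)benzophenone F4. N-Methylation with iodomethane in MeCN at rt would give {[3-benzoyl-2,6-dihydroxy-4-(3-methylbut-2-enyloxy)phenyl]methyl}trimethylammonium iodide F5. Treating F5 with 21 and NaHCO3 in aqueous MeCN at rt would expel trimethylamine, and the enolate of 21 would capture the quinone methide to reach 23.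

Further compounds
F1 | step 8 | 2-bromo-3,5-bis(methoxymethoxy)-4-(methoxymethyl)phenyl benzoate | O=C(Oc1cc(OCOC)c(COC)c(OCOC)c1Br)c1ccccc1
F2 | step 10 | 2-(allyloxy)-4,6-bis(methoxymethoxy)-5-(methoxymethyl)benzophenone | C=CCOc1cc(OCOC)c(COC)c(OCOC)c1C(=O)c1ccccc1
F3 | step 10 | 2-(allyloxy)-4,6-dihydroxy-5-(methoxymethyl)benzophenone | C=CCOc1cc(O)c(COC)c(O)c1C(=O)c1ccccc1
F4 | step 13 | 5-[(dimethylamino)methyl]-4,6-dihydroxy-2-(3-methylbut-2-enyloxy)benzophenone | CC(C)=CCOc1cc(O)c(CN(C)C)c(O)c1C(=O)c1ccccc1
F5 | step 13 | {[3-benzoyl-2,6-dihydroxy-4-(3-methylbut-2-enyloxy)phenyl]methyl}trimethylammonium iodide | CC(C)=CCOc1cc(O)c(C[N+](C)(C)C)c(O)c1C(=O)c1ccccc1.[I-]
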